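In a one-step world substrate meets reagent one to one, and each reagent buys one target. The south run charges a different price.

| setting | south | flask |
|---|---|---|
| substrate | 0.067 M (in portions, 2) | 0.067 M (in portions, 2) |
| reagent | 0.095 M | 0.0636 M |
| remark | run made earlier; portions every 15 h | the portions of substrate follow each other after 15 h, the first at the start |
| time |  | 12 d |

- south (time / d: substrate / %, side product / %, target / %): 0.208: 30.9, 5.9, 12.6; 0.333: 24.1, 9.2, 14.7; 0.417: 22.3, 14.2, 12.4; 0.625: 19.2, 17.2, 14.9; 1.04: 38.7, 44.1, 15.7; 1.67: 27.6, 66.2, 7.7; 2.50: 24.6, 71.5, 3.6

(each reading ± 1 percentage point)

- a species is counted by the substrate in it: one side product counts as two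
- the reaction counts as stopped when no species that holds the substrate changes by six tenths of a point or more over the second half of the time

* which holds at 12 d: what has brought the reaction to rest, or that it has not come to rest (all of the substrate has reacted / it is still moving / the reagent has run out first)
* conversion of substrate at 12 d
* amount of side product at 12 d, in percent of the substrate charged

Each side product holds one target once made, so the fraction of the charge made into target is target plus half the side product. The pace of that sum, per day, in the south run:

- up to 0.208 d: 0.748 d⁻¹
- 0.625 d to 1.04 d: 0.343 d⁻¹
- 1.04 d to 1.67 d: 0.0484 d⁻¹

The first slowing is a factor 2.18, although the second portion has just lifted substrate to 69.2%. The next is a factor 7.09, larger than the factor of 1.40 between the substrate readings at the two ends of that interval, so the slowing points to the reagent side.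

The sum stops at 39.3% as a reading, with 24.6% substrate still present. If the stall is the end of the reagent, the south run paid 3.60. This reagent price, reagent charged per target made, lies above one, so reagent also goes some other way.

My own reckoning at that price gives the flask 26.3% target made and 52.7% side product. That price was read at 0.095 M of reagent; the flask holds less, 0.0636 M.

The forecast, on slightly different figures, says the reagent has run out first, conversion 54% and side product 53.5%: “reagent is used up, at about 3.5 equivalents” for each substrate turned into target.

The flask gives the reagent has run out first, conversion 72.3% and side product 72.3%.

    2 reagent → self-condensation product (k = 5.00 × 10⁻⁴ L mol⁻¹ s⁻¹)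
    substrate + reagent → target, rate k2*[substrate]^2*[reagent]^0.5 (k = 0.00350 L¹·⁵ mol⁻¹·⁵ s⁻¹)
    substrate + target → side product (k = 7.10 × 10⁻⁴ L mol⁻¹ s⁻¹)

In the flask, self-condensation of reagent has half of its turnover done by 0.0933 d, sooner than the 0.891 d of the step to side product, and at 12.0 d the limiting reagent stands at 0% of its charge against 28% for substrate. The flask turned 36.1% of its substrate charge into target, a price of 2.63, below the south run's 3.60, and the neighbour with 0.11 M of substrate, ending at 62.1% side product, pays 1.86.

The readings are calculated for an exercise; noise was put on by code.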